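**Plan**

Numbering follows the drimanes: ring A is C1–C5 and C10, ring B is C5–C10, C4 carries the gem-dimethyl group, C10 the angular methyl, C9 the side chain (C11 onward).
- Cuts: C9–C11 together with C9–H (back to a C9 ketone), then C1–C10, then C10–CH3 and C3–C4; what remains is (R)-carvone.
- Enabling feature: ring B with its C8 methyl, C7=C8 alkene and C4 on C5 is the p-menthene skeleton of carvone. C10 is the α′ carbon beside the C9 carbonyl, so it can take CH3 and a radical leaving group, and it sits 1,3 to the isopropenyl carbon C4 across C5.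
- Forward: an iron-hydride Giese coupling turns the isopropenyl group into C4(CH3)2–C3–C2–C1≡N; enolate chemistry loads C10 with CH3 and PhSe; i-Bu2AlH takes C9 to the alcohol and C1 to the aldehyde; the C10 radical closes ring A onto a traceless N-aziridinyl imine.
- Ring B is bought, ring A is closed in step 8, and the C16 chain is joined to C9 last (organolithium addition, then palladium/formate exchange of C9–O for C9–H with the alkene kept at C7=C8).
- Stereochemistry: C5 comes from (R)-carvone; C10 is relayed from C5 in the radical closure (chair-like, trans fusion); C9 is relayed from C10 (addition anti to the angular methyl, hydride delivered anti to the carbonate).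

Key step: step 8

Remark: (3E,7E)-homofarnesol 15 is taken as a catalogue compound; epimers at C10 (4–12), at C9 (8–13) and at the aziridine carbon (12) are carried on together, because C10 becomes a planar radical, C9 a ketone and the aziridine carbon styrene.

**Route**

Step 1
Reactants: 1 (R)-(−)-carvone
Product: 2 4-methyl-4-[(1R)-4-methyl-5-oxocyclohex-3-en-1-yl]pentanenitrile
Conditions: Fe(acac)3 (30 mol %), PhSiH3, acrylonitrile (3 equiv), EtOH/(CH2OH)2, 60 °C
Reagents that add atoms: acrylonitrile, C=CC#N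
Why: Iron-hydride hydrogen-atom transfer to the CH2 terminus of the electron-rich 1,1-disubstituted alkene (the enone alkene is electron-poor and should not accept the hydrogen atom) gives the tertiary C4 radical, which adds to acrylonitrile in a Giese-type reductive olefin coupling; this makes the C4 gem-dimethyl centre and brings in C3, C2 and C1 without touching C5.

Step 2
Reactants: 2 4-methyl-4-[(1R)-4-methyl-5-oxocyclohex-3-en-1-yl]pentanenitrile
Product: 4 4-[(1R,6S)-4,6-dimethyl-5-oxocyclohex-3-en-1-yl]-4-methylpentanenitrile, via lithium enolate 3 (not isolated)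
Conditions: LiN(i-Pr)2, THF, −78 °C; MeI, −78 to 0 °C
Reagents that add atoms: iodomethane, CI
Why: Kinetic α′-deprotonation of the enone (the C10 hydrogens are far more acidic than those beside the nitrile) followed by C-alkylation of the cross-conjugated enolate; the methyl group should enter anti to the C5 substituent, but the C10 configuration is of no consequence.

Step 3
Reactants: 4 4-[(1R,6S)-4,6-dimethyl-5-oxocyclohex-3-en-1-yl]-4-methylpentanenitrile
Product: 6 4-[(1S,6S)-4,6-dimethyl-5-oxo-6-(phenylselanyl)cyclohex-3-en-1-yl]-4-methylpentanenitrile, via lithium enolate 5 (not isolated)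
Conditions: LiN(i-Pr)2, THF, −78 to −30 °C; PhSeBr, −78 °C
Reagents that add atoms: benzeneselenenyl bromide, Br[Se]c1ccccc1
Why: The last C10 hydrogen is removed to give the tetrasubstituted enolate, which is selenenylated on carbon (standard α-selenenylation of a ketone enolate) to install the tertiary C–Se bond that serves as the radical source in step 8.

Step 4
Reactants: 6 4-[(1S,6S)-4,6-dimethyl-5-oxo-6-(phenylselanyl)cyclohex-3-en-1-yl]-4-methylpentanenitrile
Product: 8 4-[(1S,5S,6S)-5-hydroxy-4,6-dimethyl-6-(phenylselanyl)cyclohex-3-en-1-yl]-4-methylpentanal, via aluminium alkoxide–iminoalane 7 (not isolated)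
Conditions: i-Bu2AlH (3.5 equiv), CH2Cl2, −78 °C; aq. potassium sodium tartrate
Reagents that add atoms: water, O
Why: i-Bu2AlH reduces the enone carbonyl 1,2 and the nitrile to the N-aluminio imine, which is hydrolysed on work-up to the aldehyde; C9 becomes sp3 (needed for step 8) and C1 reaches the aldehyde level, while the new C9 carbinol centre is erased again in step 9.

Step 5
Reactants: 9 (±)-1-phenylethane-1,2-diol
Product: 10 (±)-1-phenylethane-1,2-diyl dimethanesulfonate
Conditions: MsCl, Et3N, CH2Cl2, 0 °C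
Reagents that add atoms: methanesulfonyl chloride, CS(=O)(=O)Cl
Why: Routine sulfonylation of both hydroxyl groups; the stereocentre of this reagent plays no role because it leaves as styrene in step 8.

Step 6
Reactants: 10 (±)-1-phenylethane-1,2-diyl dimethanesulfonate
Product: 11 (±)-1-amino-2-phenylaziridine
Conditions: N2H4·H2O (excess), pentane, 23 °C
Reagents that add atoms: hydrazine, NN
Why: Double nucleophilic substitution by hydrazine (primary mesylate first, then 3-exo-tet closure at the benzylic carbon) is the established way to this N-aminoaziridine, which is used fresh.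

Step 7
Reactants: 8 4-[(1S,5S,6S)-5-hydroxy-4,6-dimethyl-6-(phenylselanyl)cyclohex-3-en-1-yl]-4-methylpentanal; 11 (±)-1-amino-2-phenylaziridine
Product: 12 (E)-N-(2-phenylaziridin-1-yl)imine of aldehyde 8
Conditions: CH2Cl2, MgSO4, 0 °C
Reagents that add atoms: none
Why: Hydrazone formation between the aldehyde and the N-amino group is fast at 0 °C, where the thermally labile N-aziridinyl imine survives; the free C9 hydroxyl and the selenide should not interfere.

Step 8
Reactants: 12 (E)-N-(2-phenylaziridin-1-yl)imine of aldehyde 8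
Product: 13 (1S,4aS,8aS)-2,5,5,8a-tetramethyl-1,4,4a,5,6,7,8,8a-octahydronaphthalen-1-ol
Conditions: Bu3SnH (1.3 equiv, syringe pump), AIBN, PhH (0.01 M), 80 °C
Reagents that add atoms: none
Why: Bu3Sn• abstracts the phenylselanyl group from C10; the tertiary radical adds to the imine carbon C1, the aminyl radical opens the aziridine and expels styrene and N2, and the resulting C1 radical is reduced by Bu3SnH, so the former aldehyde carbon ends as the C1 methylene with nothing left to remove. The closest known reaction type is the tin-mediated radical cyclization onto N-aziridinyl imines, used for consecutive C–C bond formation at a carbonyl carbon. Ring A (C10, C5, C4, C3, C2, C1) closes in the 6-exo-trig mode. C10 is the only new stereocentre and is controlled by C5: with C9 at the alcohol level ring B is a cyclohex-3-ene half-chair puckered at C5 and C10, the bulky C4 arm on C5 is equatorial, and the acceptor should reach the radical on the face of the axial H-5 through a chair-like array in which both ring B bonds are equatorial on the new ring and the C10 methyl is axial, i.e. trans fusion, as in the second ring closure of radical polyene cyclizations. The step needs trans over cis fusion and ring closure over premature hydrogen transfer or 1,2-vinyl shift of C8 from C9 to C10; the first is secured by having reduced the C9 ketone (a C9 carbonyl would flatten C9–C10 and force cis closure from the C5 tether), the second by the high rate of addition to the C=N acceptor and slow addition of the stannane.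

Step 9
Reactants: 13 (1S,4aS,8aS)-2,5,5,8a-tetramethyl-1,4,4a,5,6,7,8,8a-octahydronaphthalen-1-ol
Product: 14 (4aS,8aS)-2,5,5,8a-tetramethyl-4a,5,6,7,8,8a-hexahydronaphthalen-1(4H)-one
Conditions: Dess–Martin periodinane, NaHCO3, CH2Cl2, 0 to 23 °C
Reagents that add atoms: none
Why: Dess–Martin oxidation of the secondary allylic alcohol; both C9 epimers converge on one enone and the two ring-fusion centres are untouched.

Step 10
Reactants: 15 (3E,7E)-4,8,12-trimethyltrideca-3,7,11-trien-1-ol
Product: 16 (3E,7E)-1-iodo-4,8,12-trimethyltrideca-3,7,11-triene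
Conditions: I2, PPh3, imidazole, CH2Cl2, 0 to 23 °C
Reagents that add atoms: iodine, II
Why: Appel-type iodination of a primary alcohol under neutral conditions that should leave the three trisubstituted alkenes and their geometry untouched.

Step 11
Reactants: 16 (3E,7E)-1-iodo-4,8,12-trimethyltrideca-3,7,11-triene; 14 (4aS,8aS)-2,5,5,8a-tetramethyl-4a,5,6,7,8,8a-hexahydronaphthalen-1(4H)-one
Product: 19 methyl (1S,4aS,8aS)-2,5,5,8a-tetramethyl-1-[(3E,7E)-4,8,12-trimethyltrideca-3,7,11-trien-1-yl]-1,4,4a,5,6,7,8,8a-octahydronaphthalen-1-yl carbonate, via homofarnesyllithium 17 (not isolated), via lithium alkoxide 18 (not isolated)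
Conditions: 16, t-BuLi (2.1 equiv), Et2O/pentane, −78 °C; 14, −78 to 0 °C; ClCO2Me, 0 to 23 °C
Reagents that add atoms: methyl chloroformate, COC(=O)Cl
Why: Iodine–lithium exchange gives the primary alkyllithium, which should add 1,2 to the enone carbonyl from the α face, anti to the axial C10 methyl (as in additions to 17-keto steroids), placing the oxygen 9β; the tertiary alkoxide is acylated in the flask to the allylic carbonate.

Step 12
Reactants: 19 methyl (1S,4aS,8aS)-2,5,5,8a-tetramethyl-1-[(3E,7E)-4,8,12-trimethyltrideca-3,7,11-trien-1-yl]-1,4,4a,5,6,7,8,8a-octahydronaphthalen-1-yl carbonate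
Product: 20 (1S,4aS,8aS)-2,5,5,8a-tetramethyl-1-[(3E,7E)-4,8,12-trimethyltrideca-3,7,11-trien-1-yl]-1,4,4a,5,6,7,8,8a-octahydronaphthalene
Conditions: Pd(OAc)2 (5 mol %), Bu3P (5 mol %), HCO2NH4, 1,4-dioxane, 100 °C
Reagents that add atoms: none
Why: Palladium-catalysed formate hydrogenolysis of an allylic carbonate (Tsuji–Trost-type ionization): palladium enters anti to the 9β-carbonate on the α face of the C7–C8–C9 allyl unit, the palladium formate loses CO2, and the hydride is passed from the metal to the more substituted terminus C9 on that same face, which should give 9α-H, the β side chain and the less substituted C7=C8 alkene.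

**Compound list**

1 | (R)-(−)-carvone, (5R)-2-methyl-5-(prop-1-en-2-yl)cyclohex-2-en-1-one | O=C1C(C)=CC[C@@H](C(C)=C)C1 | starting material
2 | 4-methyl-4-[(1R)-4-methyl-5-oxocyclohex-3-en-1-yl]pentanenitrile | O=C1C(C)=CC[C@@H](C(C)(C)CCC#N)C1 | intermediate
3 | lithium enolate of 2 (cross-conjugated, C9–O, C9=C10) | [Li+].[O-]C1=C[C@H](C(C)(C)CCC#N)CC=C1C | intermediate (not isolated)
4 | 4-[(1R,6S)-4,6-dimethyl-5-oxocyclohex-3-en-1-yl]-4-methylpentanenitrile (6-methyl anti to the side chain; the 6-epimer is equally usable) | O=C1C(C)=CC[C@@H](C(C)(C)CCC#N)[C@@H]1C | intermediate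
5 | lithium enolate of 4 (tetrasubstituted C9=C10) | [Li+].[O-]C1=C(C)[C@H](C(C)(C)CCC#N)CC=C1C | intermediate (not isolated)
6 | 4-[(1S,6S)-4,6-dimethyl-5-oxo-6-(phenylselanyl)cyclohex-3-en-1-yl]-4-methylpentanenitrile | O=C1C(C)=CC[C@@H](C(C)(C)CCC#N)[C@]1(C)[Se]c2ccccc2 | intermediate
7 | O-(diisobutylaluminio) alkoxide and N-(diisobutylaluminio) aldimine derived from 6 | CC(C)C[Al](CC(C)C)O[C@H]1C(C)=CC[C@@H](C(C)(C)CCC=N[Al](CC(C)C)CC(C)C)[C@]1(C)[Se]c2ccccc2 | intermediate (not isolated)
8 | 4-[(1S,5S,6S)-5-hydroxy-4,6-dimethyl-6-(phenylselanyl)cyclohex-3-en-1-yl]-4-methylpentanal (5-epimer also formed and used) | O[C@H]1C(C)=CC[C@@H](C(C)(C)CCC=O)[C@]1(C)[Se]c2ccccc2 | intermediate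
9 | (±)-1-phenylethane-1,2-diol | OCC(O)c1ccccc1 | starting material
10 | (±)-1-phenylethane-1,2-diyl dimethanesulfonate | CS(=O)(=O)OCC(OS(C)(=O)=O)c1ccccc1 | intermediate
11 | (±)-1-amino-2-phenylaziridine | NN1CC1c1ccccc1 | intermediate
12 | (E)-N-(2-phenylaziridin-1-yl)imine of aldehyde 8 (either configuration at the aziridine carbon) | O[C@H]1C(C)=CC[C@@H](C(C)(C)CC/C=N/N3CC3c3ccccc3)[C@]1(C)[Se]c2ccccc2 | intermediate
13 | (1S,4aS,8aS)-2,5,5,8a-tetramethyl-1,4,4a,5,6,7,8,8a-octahydronaphthalen-1-ol (1-epimer also usable) | O[C@H]1C(C)=CC[C@H]2C(C)(C)CCC[C@]12C | intermediate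
14 | (4aS,8aS)-2,5,5,8a-tetramethyl-4a,5,6,7,8,8a-hexahydronaphthalen-1(4H)-one | O=C1C(C)=CC[C@H]2C(C)(C)CCC[C@]12C | intermediate
15 | (3E,7E)-4,8,12-trimethyltrideca-3,7,11-trien-1-ol (homofarnesol) | OCC/C=C(\C)CC/C=C(\C)CCC=C(C)C | starting material
16 | (3E,7E)-1-iodo-4,8,12-trimethyltrideca-3,7,11-triene | ICC/C=C(\C)CC/C=C(\C)CCC=C(C)C | intermediate
17 | [(3E,7E)-4,8,12-trimethyltrideca-3,7,11-trien-1-yl]lithium | [Li]CC/C=C(\C)CC/C=C(\C)CCC=C(C)C | intermediate (not isolated)
18 | lithium (1S,4aS,8aS)-2,5,5,8a-tetramethyl-1-[(3E,7E)-4,8,12-trimethyltrideca-3,7,11-trien-1-yl]-1,4,4a,5,6,7,8,8a-octahydronaphthalen-1-olate | [Li]O[C@@]1(CC/C=C(\C)CC/C=C(\C)CCC=C(C)C)C(C)=CC[C@H]2C(C)(C)CCC[C@]12C | intermediate (not isolated)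
19 | methyl (1S,4aS,8aS)-2,5,5,8a-tetramethyl-1-[(3E,7E)-4,8,12-trimethyltrideca-3,7,11-trien-1-yl]-1,4,4a,5,6,7,8,8a-octahydronaphthalen-1-yl carbonate | COC(=O)O[C@@]1(CC/C=C(\C)CC/C=C(\C)CCC=C(C)C)C(C)=CC[C@H]2C(C)(C)CCC[C@]12C | intermediate
20 | (1S,4aS,8aS)-2,5,5,8a-tetramethyl-1-[(3E,7E)-4,8,12-trimethyltrideca-3,7,11-trien-1-yl]-1,4,4a,5,6,7,8,8a-octahydronaphthalene | CC(C)=CCC/C(C)=C/CC/C(C)=C/CC[C@H]1C(C)=CC[C@H]2C(C)(C)CCC[C@]12C | target

**Count and risks**

Total step count: 12. Longest linear sequence: 9 steps (1, 2, 3, 4, 7, 8, 9, 11, 12).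

Steps most likely to fail:

Step 8. Hydrogen-atom transfer from Bu3SnH to the hindered tertiary C10 radical, or thermal loss of styrene from the aziridinyl imine, may outrun the six-membered closure; approach on the axial face would give the cis fusion. The fallback sets out from 8 and returns at 14, using the aldehyde itself as the radical acceptor at room temperature, where the chair-like closure should be favoured more strongly. Bu3SnH with Et3B/air in toluene at 23 °C should close C10 onto the formyl carbon and give (4aS,8aR)-2,5,5,8a-tetramethyl-1,4,4a,5,6,7,8,8a-octahydronaphthalene-1,8-diol F1. MnO2 should oxidize only the allylic C9 hydroxyl to (4aS,8aR)-8-hydroxy-2,5,5,8a-tetramethyl-4a,5,6,7,8,8a-hexahydronaphthalen-1(4H)-one F2. The Burgess reagent should eliminate the C1 hydroxyl toward C2, the only side with β-hydrogens, to (4aS,8aS)-2,5,5,8a-tetramethyl-4a,5,6,8a-tetrahydronaphthalen-1(4H)-one F3. H2 over RhCl(PPh3)3 should saturate the disubstituted C1=C2 alkene and leave the trisubstituted enone, giving 14.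

Step 12. Hydride transfer to the wrong allyl terminus (C7, giving the 8,9-alkene), β-hydride elimination to dienes, or a wrong facial sense if the organolithium of step 11 added syn to the angular methyl. The fallback sets out from 14 and returns at 20 without a C9–O bond.
- Ph3P=CH2 should give (4aS,8aS)-2,5,5,8a-tetramethyl-1-methylidene-1,4,4a,5,6,7,8,8a-octahydronaphthalene F4.
- 9-Borabicyclo[3.3.1]nonane should add to the exocyclic methylene from the α face to give 9-{[(1S,4aS,8aR)-2,5,5,8a-tetramethyl-1,4,4a,5,6,7,8,8a-octahydronaphthalen-1-yl]methyl}-9-borabicyclo[3.3.1]nonane F5.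
- NaOH/H2O2 should give [(1S,4aS,8aS)-2,5,5,8a-tetramethyl-1,4,4a,5,6,7,8,8a-octahydronaphthalen-1-yl]methanol (drimenol) F6.
- I2, PPh3 and imidazole should give (1S,4aS,8aS)-1-(iodomethyl)-2,5,5,8a-tetramethyl-1,4,4a,5,6,7,8,8a-octahydronaphthalene F7.
- Mg should give {[(1S,4aS,8aS)-2,5,5,8a-tetramethyl-1,4,4a,5,6,7,8,8a-octahydronaphthalen-1-yl]methyl}magnesium iodide F8.
- Copper-catalysed coupling (Li2CuCl4, THF, −78 to 0 °C) with commercial (2E,6E)-farnesyl bromide at its primary carbon should give 20.

Step 3. Slow or misdirected deprotonation of the hindered tertiary C10–H (γ-deprotonation at C6 instead) or selenenylation on oxygen. The fallback sets out from 2 and returns at 6 by reversing the order of the two C10 substituents. Enolate 3 with PhSeBr should give 4-methyl-4-[(1S,6S)-4-methyl-5-oxo-6-(phenylselanyl)cyclohex-3-en-1-yl]pentanenitrile F9. LiN(i-Pr)2 should then form the selenium-stabilized lithium enolate of F9 F10 readily, and the small electrophile MeI should C-methylate it to 6.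

Further compounds
F1 | step 8 | (4aS,8aR)-2,5,5,8a-tetramethyl-1,4,4a,5,6,7,8,8a-octahydronaphthalene-1,8-diol (carbinol epimers) | O[C@H]1C(C)=CC[C@H]2C(C)(C)CCC(O)[C@]12C
F2 | step 8 | (4aS,8aR)-8-hydroxy-2,5,5,8a-tetramethyl-4a,5,6,7,8,8a-hexahydronaphthalen-1(4H)-one (8-epimers) | O=C1C(C)=CC[C@H]2C(C)(C)CCC(O)[C@]12C
F3 | step 8 | (4aS,8aS)-2,5,5,8a-tetramethyl-4a,5,6,8a-tetrahydronaphthalen-1(4H)-one | O=C1C(C)=CC[C@H]2C(C)(C)CC=C[C@]12C
F4 | step 12 | (4aS,8aS)-2,5,5,8a-tetramethyl-1-methylidene-1,4,4a,5,6,7,8,8a-octahydronaphthalene | C=C1C(C)=CC[C@H]2C(C)(C)CCC[C@]12C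
F5 | step 12 | 9-{[(1S,4aS,8aR)-2,5,5,8a-tetramethyl-1,4,4a,5,6,7,8,8a-octahydronaphthalen-1-yl]methyl}-9-borabicyclo[3.3.1]nonane | C([C@H]1C(C)=CC[C@H]2C(C)(C)CCC[C@]12C)B1C2CCCC1CCC2
F6 | step 12 | [(1S,4aS,8aS)-2,5,5,8a-tetramethyl-1,4,4a,5,6,7,8,8a-octahydronaphthalen-1-yl]methanol (drimenol) | OC[C@H]1C(C)=CC[C@H]2C(C)(C)CCC[C@]12C
F7 | step 12 | (1S,4aS,8aS)-1-(iodomethyl)-2,5,5,8a-tetramethyl-1,4,4a,5,6,7,8,8a-octahydronaphthalene | IC[C@H]1C(C)=CC[C@H]2C(C)(C)CCC[C@]12C
F8 | step 12 | {[(1S,4aS,8aS)-2,5,5,8a-tetramethyl-1,4,4a,5,6,7,8,8a-octahydronaphthalen-1-yl]methyl}magnesium iodide | I[Mg]C[C@H]1C(C)=CC[C@H]2C(C)(C)CCC[C@]12C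
F9 | step 3 | 4-methyl-4-[(1S,6S)-4-methyl-5-oxo-6-(phenylselanyl)cyclohex-3-en-1-yl]pentanenitrile | O=C1C(C)=CC[C@@H](C(C)(C)CCC#N)[C@@H]1[Se]c2ccccc2
F10 | step 3 | lithium enolate of F9 (C9–O, C9=C10) | [Li+].[O-]C1=C([Se]c2ccccc2)[C@H](C(C)(C)CCC#N)CC=C1C
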